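Atoms are numbered by position in the target SMILES: ring A is C8-C9-C11-C14-C36, ring B C8-C25-C23-C15-C14-C36, ring C C8-C25-C27-C34-C36, ring D the lactone C27-C29-C31-O33-C34. Ring D shares its C27-C34 bond with ring C and has its ring oxygen on C34, which is the pattern a ketone (C34=O33), an alkene (C27=C29) and CO give in one [2+2+1] event.
Cuts, from the target backwards: C4=C5 (aldol condensation) and C15-C16 (acylation) for the two dienoyl chains, C29-C30 (methylenation, hydrogenation), then C27-C34, C29-C31 and C31-O33 together; the bicyclic precursor is cut at C25-C26, C11-O13, C11-C12, C14-C15, C36-C34, C8-C6 and C8-C25.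
Forward: ring A is bought as (R)-4-silyloxycyclopentenone; a 3,5-dimethylisoxazole (masked C23/C27 diketone) is coupled to C8; C34 and C6 enter by conjugate addition and aldol trapping; ring B closes by Michael addition of the isoxazole methyl carbon C15 to C14; rings C and D close together in the titanium step; C30 and the two dienoyl chains come last.
The alkene partner is the methylene silyl enol ether of a C25 acetyl group: a trisubstituted enol ether carrying C30 would need its methyl cis to quaternary C25, which enolisation does not deliver, so C30 is added after the key step.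
Stereochemistry: the C14 silyloxy group of the enone directs the cuprate (C36) and is then eliminated; C8 is set anti to C36, C14 by the tether, C11 by exo hydroxylation, C25 by endo methylation, C27 and C34 by the cis-fused metallacycle on the endo face, C29 by hydrogenation from the open face.

Key step: step 14

Remark: the carbinol centres at C6 (made in step 3, oxidised in step 17) and at C4 (intermediates 30 and 31, eliminated in step 18) and the alkene geometry of F3, F4 and F5 have no consequence and are left open in the SMILES; "exo" means the face turned towards the one-carbon bridge C36.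

Step 1
Reactants: 1 (R)-4-(tert-butyldimethylsilyloxy)cyclopent-2-en-1-one
Product: 2 (R)-4-(tert-butyldimethylsilyloxy)-2-iodocyclopent-2-en-1-one
Conditions: I2, pyridine, CH2Cl2, 0 °C to rt
Reagents that add atoms: iodine, II
Why: α-Iodination of the enone by pyridine addition, iodination of the enolate and elimination is standard for 4-silyloxycyclopentenones and does not touch the C14 centre.

Step 2
Reactants: 2 (R)-4-(tert-butyldimethylsilyloxy)-2-iodocyclopent-2-en-1-one; 3 3,5-dimethylisoxazole-4-boronic acid pinacol ester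
Product: 4 (R)-4-(tert-butyldimethylsilyloxy)-2-(3,5-dimethylisoxazol-4-yl)cyclopent-2-en-1-one
Conditions: PdCl2(PhCN)2 (5 mol %), AsPh3, Ag2O, THF/H2O, rt
Reagents that add atoms: none
Why: Suzuki–Miyaura coupling of an α-iodoenone under Ag2O activation runs at room temperature without a soluble base, so the β-silyloxy ketone is not eliminated, and it places the masked diketone carbons C25, C23, C15, C27 and C29 on C8.

Step 3
Reactants: 4 (R)-4-(tert-butyldimethylsilyloxy)-2-(3,5-dimethylisoxazol-4-yl)cyclopent-2-en-1-one; 5 isopropenylmagnesium bromide; 6 acetaldehyde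
Product: 7 (2R,3R,4R)-4-(tert-butyldimethylsilyloxy)-2-(3,5-dimethylisoxazol-4-yl)-2-(1-hydroxyethyl)-3-(prop-1-en-2-yl)cyclopentan-1-one
Conditions: CH2=C(CH3)MgBr, CuBr·SMe2 (20 mol %), THF, −78 °C; then CH3CHO, −78 °C; aq. NH4Cl
Reagents that add atoms: none
Why: Copper-catalysed conjugate addition places the isopropenyl group on C36 anti to the C14 silyloxy group, and the magnesium enolate then adds to acetaldehyde anti to that new group (conjugate addition–aldol trapping), which sets quaternary C8 with the isoxazole cis to C34.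

Step 4
Reactants: 7 (2R,3R,4R)-4-(tert-butyldimethylsilyloxy)-2-(3,5-dimethylisoxazol-4-yl)-2-(1-hydroxyethyl)-3-(prop-1-en-2-yl)cyclopentan-1-one
Product: 8 O-benzyl ether of 7 at the C6 hydroxyl
Conditions: BnOC(=NH)CCl3, TfOH (5 mol %), CH2Cl2/cyclohexane, 0 °C
Reagents that add atoms: benzyl 2,2,2-trichloroacetimidate, N=C(OCc1ccccc1)C(Cl)(Cl)Cl
Why: Acid-catalysed O-benzylation with the trichloroacetimidate avoids base, which would cause retro-aldol cleavage or premature loss of the silyloxy group.

Step 5
Reactants: 8 O-benzyl ether of 7 at the C6 hydroxyl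
Product: 9 5-[1-(benzyloxy)ethyl]-5-(3,5-dimethylisoxazol-4-yl)-4-(prop-1-en-2-yl)cyclopent-2-en-1-one (isopropenyl cis to the isoxazole)
Conditions: DBU, CH2Cl2, 0 °C
Reagents that add atoms: none
Why: E1cB elimination of silanolate from the β-silyloxy ketone, which can enolise only towards C11, gives the C11=C14 enone that serves as Michael acceptor.

Step 6
Reactants: 9 5-[1-(benzyloxy)ethyl]-5-(3,5-dimethylisoxazol-4-yl)-4-(prop-1-en-2-yl)cyclopent-2-en-1-one
Product: 11 isoxazole-fused bicyclo[3.2.1]octanone (rings A and B; C8 CH(OBn)CH3; C36 isopropenyl syn to the isoxazole bridge; C11 H(CH3) methyl exo), via lithium enolate 10 (not isolated)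
Conditions: LiN(i-Pr)2 (1.1 equiv), THF, −78 °C; then MeI, DMPU, −78 to 0 °C
Reagents that add atoms: iodomethane, CI
Why: Lateral lithiation of the isoxazole 5-methyl group (the γ-hydrogen on C36 is shielded by the cis CH(OBn)CH3 group) and intramolecular Michael addition to C14, possible only on the face that carries the isoxazole, close ring B and set C14; the enolate is then C-methylated (tandem Michael addition–alkylation), and either C11 epimer converges in step 7.

Step 7
Reactants: 11 isoxazole-fused bicyclo[3.2.1]octanone with C11 H(CH3)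
Product: 13 C11 tertiary triethylsilyl ether (OSiEt3 exo; CH3 endo), via potassium alkoxide 12 (not isolated)
Conditions: KN(SiMe3)2, THF, −78 to −40 °C; 2-(phenylsulfonyl)-3-phenyloxaziridine, −78 °C; then Et3SiCl, −78 to 0 °C
Reagents that add atoms: 2-(phenylsulfonyl)-3-phenyloxaziridine, O=S(=O)(c1ccccc1)N1OC1c1ccccc1; chlorotriethylsilane, CC[Si](Cl)(CC)CC
Why: C9 can enolise only towards C11 and the isoxazole masks the other carbonyl groups, so enolate oxidation by the N-sulfonyloxaziridine on the exo face sets C11 with oxygen exo and methyl endo, and the alkoxide is silylated in the same flask.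

Step 8
Reactants: 13 C11 tertiary triethylsilyl ether
Product: 14 C34 methyl ketone (acetyl on C36 syn to the isoxazole bridge)
Conditions: O3, CH2Cl2/MeOH, −78 °C; Me2S
Reagents that add atoms: ozone, [O-][O+]=O
Why: Ozonolysis with reductive work-up cleaves the 1,1-disubstituted alkene, which is far more reactive towards ozone than the electron-poor isoxazole or the benzyl ether.

Step 9
Reactants: 14 C34 methyl ketone
Product: 15 C34 enol acetate (1-acetoxyvinyl group on C36)
Conditions: LiN(i-Pr)2 (1.1 equiv), THF, −78 °C; Ac2O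
Reagents that add atoms: acetic anhydride, CC(=O)OC(C)=O
Why: Kinetic deprotonation of the only enolisable ketone at its methyl group and O-acetylation of the lithium enolate store the C34 carbonyl as an enol ester, which also freezes the C36 configuration.

Step 10
Reactants: 15 C34 enol acetate
Product: 17 bicyclic 2-acetyl ketone drawn as its enol (C23 ketone in ring B; C27 acetyl on C25), via enaminone 16 (not isolated)
Conditions: Mo(CO)6, MeCN/H2O, 80 °C; then oxalic acid, THF/H2O, rt
Reagents that add atoms: water, O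
Why: Reductive cleavage of the isoxazole N–O bond by Mo(CO)6 gives the vinylogous amide and its hydrolysis releases the 1,3-diketone, the classical use of an isoxazole as a masked β-diketone; the enol ester tolerates dilute aqueous acid.

Step 11
Reactants: 17 bicyclic 2-acetyl ketone
Product: 18 C25-methylated diketone (C26 endo; C27 acetyl exo)
Conditions: MeI, K2CO3, acetone, 45 °C
Reagents that add atoms: iodomethane, CI
Why: C-Alkylation of the cyclic β-diketone enolate builds quaternary C25; the methyl should enter on the endo face because the exo face is covered by the 1-acetoxyvinyl group on C36, which leaves the acetyl group exo and next to C34.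

Step 12
Reactants: 18 C25-methylated diketone
Product: 19 bis(triethylsilyl) enol ether C23(OSiEt3)=C15 and C27(OSiEt3)=C29H2 carrying the C34 enol acetate
Conditions: Et3SiOTf (2.5 equiv), Et3N, CH2Cl2, −78 to 0 °C
Reagents that add atoms: triethylsilyl trifluoromethanesulfonate, CC[Si](CC)(CC)OS(=O)(=O)C(F)(F)F
Why: Soft enolisation with silyl triflate and amine converts both enolisable ketones into their only possible silyl enol ethers, while C9 has no α-hydrogen and C34 is masked.

Step 13
Reactants: 19 bis(triethylsilyl) enol ether carrying the C34 enol acetate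
Product: 20 key-step precursor (C34 acetyl on C36; C27(OSiEt3)=C29H2 on C25; C23 triethylsilyl enol ether; O13 SiEt3; C6 CH(OBn)CH3)
Conditions: pyrrolidine (1.5 equiv), THF, 0 °C to rt
Reagents that add atoms: none
Why: Aminolysis of the enol ester, an activated ester, releases the C34 methyl ketone under non-hydrolytic conditions that leave silyl enol ethers intact.

Step 14
Reactants: 20 key-step precursor; 21 carbon monoxide
Product: 23 tetracyclic lactone (rings A to D; C29 H2; O13 and O28 SiEt3; C23 triethylsilyl enol ether; C6 CH(OBn)CH3), via oxatitanacyclopentane 22 (not isolated)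
Conditions: Cp2Ti(PMe3)2 (1.2 equiv), toluene, rt; then CO (2 atm), 70 °C
Reagents that add atoms: none
Why: Proposed new method: divalent titanium in Cp2Ti(PMe3)2 loses a phosphine, binds the C34 ketone side-on and couples it oxidatively with the electron-rich C27=C29 enol ether to oxatitanacyclopentane 22, which forms C27–C34 and closes ring C in a 5-exo sense; CO then inserts into the Ti–C29 bond and reductive elimination of the acyl alkoxide forms C31–O33 and closes the five-membered lactone ring D, so the ketone oxygen ends as ring oxygen O33. The closest known reaction type is the titanocene-mediated hetero-Pauson–Khand reaction of δ,ε-unsaturated ketones with CO, known for simple terminal alkenes, and the terminal CH2 of this enol ether keeps the substrate near that precedent. C27 and C34 are set together: the metallacycle can only be cis-fused, and it has to form on the endo face of the C27–C34 unit (towards the C23–C15–C14 bridge), which is expected because the exo face is covered by the CH(OBn)CH3 group on C8 while the planar C23=C15 enol ether leaves the endo side open. Chemoselectivity rests on the substrate: C34 is the only ketone that is δ,ε-related to an alkene, C9 can close no five-membered ring with either enol ether, and C6 and C23 are masked as ether and enol ether.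

Step 15
Reactants: 23 tetracyclic lactone
Product: 26 α-methylene lactone (C29=C30H2), via Mannich base 24 (not isolated), via ammonium iodide 25 (not isolated)
Conditions: LiN(i-Pr)2, THF, −78 °C; CH2=NMe2+ I−, −78 to 0 °C; then MeI, CH2Cl2, rt; DBU
Reagents that add atoms: dimethylmethyleneiminium iodide, C=[N+](C)C.[I-]
Why: Mannich reaction of the lactone lithium enolate (C29 is the only acidic position, since C23 is an enol ether and C9 has no α-hydrogen), followed by quaternisation and elimination, is the standard α-methylenation of lactones.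

Step 16
Reactants: 26 α-methylene lactone
Product: 27 C29-methyl lactone with free C6 carbinol (C30 cis to C25)
Conditions: H2 (1 atm), Pd(OH)2/C, NaHCO3, EtOAc, rt
Reagents that add atoms: none
Why: Heterogeneous hydrogenation delivers hydrogen to the exocyclic methylene from the open outer face of ring D (the inner face is covered by the C23–C15–C14 bridge), which sets C29, and the same conditions hydrogenolyse the benzyl ether while the hindered trisubstituted silyl enol ether should survive.

Step 17
Reactants: 27 C29-methyl lactone with free C6 carbinol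
Product: 28 C6 methyl ketone
Conditions: Dess–Martin periodinane, pyridine, CH2Cl2, 0 °C to rt
Reagents that add atoms: none
Why: Dess–Martin oxidation of the secondary alcohol gives the acetyl group on C8, and the pyridine buffer protects the silyl enol ether.

Step 18
Reactants: 28 C6 methyl ketone; 29 (E)-but-2-enal
Product: 32 C6 (2E,4E)-hexa-2,4-dienoyl ketone with C23 still a triethylsilyl enol ether, via lithium aldolate 30 (not isolated), via mesylate 31 (not isolated)
Conditions: LiN(i-Pr)2 (1.1 equiv), THF, −78 °C; (E)-CH3CH=CHCHO; then MsCl, Et3N, −78 °C to rt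
Reagents that add atoms: none
Why: The kinetic lithium enolate of the methyl ketone (the only ketone with free α-hydrogens, and more acidic than the lactone C29–H) adds to the aldehyde carbonyl, and E1cB elimination of the mesylate gives the (E,E)-dienone (aldol condensation).

Step 19
Reactants: 33 (2E,4E)-hexa-2,4-dienoic acid
Product: 34 (2E,4E)-hexa-2,4-dienoyl chloride
Conditions: (COCl)2, DMF (cat.), CH2Cl2, 0 °C to rt
Reagents that add atoms: oxalyl chloride, ClC(=O)C(Cl)=O
Why: Conversion of a carboxylic acid into its chloride with oxalyl chloride and catalytic DMF is routine and leaves the diene untouched.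

Step 20
Reactants: 32 C6 hexadienoyl ketone with C23 triethylsilyl enol ether; 34 (2E,4E)-hexa-2,4-dienoyl chloride
Product: 35 bis(triethylsilyl) ether of the target (O13 and O28)
Conditions: ZnCl2 (1.2 equiv), CH2Cl2/Et2O, 0 °C to rt
Reagents that add atoms: none
Why: Lewis-acid-promoted C-acylation of a silyl enol ether by an acid chloride occurs regiospecifically at C15 and gives the β-diketone, which rests as the hydrogen-bonded enol with the C16 hydroxyl cis to the C23 carbonyl.

Step 21
Reactants: 35 bis(triethylsilyl) ether of the target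
Product: 36 CNP0231466.1 (target)
Conditions: HF·pyridine, THF, 0 °C to rt
Reagents that add atoms: none
Why: Fluoride cleaves the two tertiary triethylsilyl ethers without affecting the dienone, the enolised β-diketone or the β-hydroxy lactone.

Compound list
1 | (R)-4-(tert-butyldimethylsilyloxy)cyclopent-2-en-1-one | O=C1C[C@@H](O[Si](C)(C)C(C)(C)C)C=C1 | starting material
2 | (R)-4-(tert-butyldimethylsilyloxy)-2-iodocyclopent-2-en-1-one | O=C1C[C@@H](O[Si](C)(C)C(C)(C)C)C=C1I | intermediate
3 | 3,5-dimethylisoxazole-4-boronic acid pinacol ester | Cc1noc(C)c1B1OC(C)(C)C(C)(C)O1 | starting material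
4 | (R)-4-(tert-butyldimethylsilyloxy)-2-(3,5-dimethylisoxazol-4-yl)cyclopent-2-en-1-one | O=C1C[C@@H](O[Si](C)(C)C(C)(C)C)C=C1c1c(C)noc1C | intermediate
5 | isopropenylmagnesium bromide | C=C(C)[Mg]Br | starting material
6 | acetaldehyde | CC=O | starting material
7 | (2R,3R,4R)-4-(tert-butyldimethylsilyloxy)-2-(3,5-dimethylisoxazol-4-yl)-2-(1-hydroxyethyl)-3-(prop-1-en-2-yl)cyclopentan-1-one; isopropenyl trans to the silyloxy group, cis to the isoxazole | CC(=C)[C@@H]1[C@](C(O)C)(c2c(C)noc2C)C(=O)C[C@H]1O[Si](C)(C)C(C)(C)C | intermediate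
8 | O-benzyl ether of 7 at the C6 hydroxyl | CC(=C)[C@@H]1[C@](C(OCc3ccccc3)C)(c2c(C)noc2C)C(=O)C[C@H]1O[Si](C)(C)C(C)(C)C | intermediate
9 | 5-[1-(benzyloxy)ethyl]-5-(3,5-dimethylisoxazol-4-yl)-4-(prop-1-en-2-yl)cyclopent-2-en-1-one; isopropenyl cis to the isoxazole | CC(=C)[C@@H]1[C@](C(OCc3ccccc3)C)(c2c(C)noc2C)C(=O)C=C1 | intermediate
10 | lithium enolate (C9–O–Li, C9=C11) of the ring-closed isoxazole-fused bicycle | CC(=C)[C@H]1[C@H]2Cc3onc(C)c3[C@]1(C(OCc4ccccc4)C)C(O[Li])=C2 | intermediate
11 | isoxazole-fused bicyclo[3.2.1]octanone: C9 ketone; C11 H(CH3) with methyl exo; C8 CH(OBn)CH3; C36 isopropenyl syn to the isoxazole bridge | CC(=C)[C@H]1[C@H]2Cc3onc(C)c3[C@]1(C(OCc4ccccc4)C)C(=O)[C@H]2C | intermediate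
12 | potassium alkoxide of the C11 α-hydroxy ketone (O exo, CH3 endo) | CC(=C)[C@H]1[C@H]2Cc3onc(C)c3[C@]1(C(OCc4ccccc4)C)C(=O)[C@@]2(C)O[K] | intermediate
13 | C11 tertiary triethylsilyl ether of the α-hydroxy ketone | CC(=C)[C@H]1[C@H]2Cc3onc(C)c3[C@]1(C(OCc4ccccc4)C)C(=O)[C@@]2(C)O[Si](CC)(CC)CC | intermediate
14 | C34 methyl ketone (acetyl on C36 syn to the isoxazole bridge) | CC(=O)[C@H]1[C@H]2Cc3onc(C)c3[C@]1(C(OCc4ccccc4)C)C(=O)[C@@]2(C)O[Si](CC)(CC)CC | intermediate
15 | C34 enol acetate (1-acetoxyvinyl on C36) | CC(=O)OC(=C)[C@H]1[C@H]2Cc3onc(C)c3[C@]1(C(OCc4ccccc4)C)C(=O)[C@@]2(C)O[Si](CC)(CC)CC | intermediate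
16 | enaminone from N–O cleavage (C23 ketone; C25=C27(NH2)CH3) | CC(=O)OC(=C)[C@H]1[C@H]2CC(=O)/C(=C(\N)C)[C@]1(C(OCc4ccccc4)C)C(=O)[C@@]2(C)O[Si](CC)(CC)CC | intermediate
17 | bicyclic 2-acetyl ketone as its enol (C23 ketone; C25=C27(OH)CH3) | CC(=O)OC(=C)[C@H]1[C@H]2CC(=O)/C(=C(\O)C)[C@]1(C(OCc4ccccc4)C)C(=O)[C@@]2(C)O[Si](CC)(CC)CC | intermediate
18 | C25-methylated diketone (C26 endo; C27 acetyl exo) | CC(=O)OC(=C)[C@H]1[C@H]2CC(=O)[C@@](C)(C(C)=O)[C@]1(C(OCc4ccccc4)C)C(=O)[C@@]2(C)O[Si](CC)(CC)CC | intermediate
19 | bis(triethylsilyl) enol ether (C23(OSiEt3)=C15; C27(OSiEt3)=C29H2) carrying the C34 enol acetate | CC(=O)OC(=C)[C@H]1[C@H]2C=C(O[Si](CC)(CC)CC)[C@@](C)(C(=C)O[Si](CC)(CC)CC)[C@]1(C(OCc4ccccc4)C)C(=O)[C@@]2(C)O[Si](CC)(CC)CC | intermediate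
20 | key-step precursor: bicyclo[3.2.1]octanone with C34 acetyl on C36, C27(OSiEt3)=C29H2 on C25, C23 triethylsilyl enol ether, O13 SiEt3, C6 CH(OBn)CH3 | CC(=O)[C@H]1[C@H]2C=C(O[Si](CC)(CC)CC)[C@@](C)(C(=C)O[Si](CC)(CC)CC)[C@]1(C(OCc4ccccc4)C)C(=O)[C@@]2(C)O[Si](CC)(CC)CC | intermediate
21 | carbon monoxide | [C-]#[O+] | starting material
22 | oxatitanacyclopentane (Cp2Ti bonded to O33 and C29; ring C closed) | CC(OCc4ccccc4)[C@]12C(=O)[C@@](C)(O[Si](CC)(CC)CC)[C@@H]3C=C(O[Si](CC)(CC)CC)[C@@]1(C)[C@@]1(O[Si](CC)(CC)CC)C[Ti](C5C=CC=C5)(C5C=CC=C5)O[C@@]1(C)[C@@H]32 | intermediate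
23 | tetracyclic lactone (rings A to D; C29 H2; O13 and O28 SiEt3; C23 triethylsilyl enol ether; C6 CH(OBn)CH3) | CC(OCc4ccccc4)[C@]12C(=O)[C@@](C)(O[Si](CC)(CC)CC)[C@@H]3C=C(O[Si](CC)(CC)CC)[C@@]1(C)[C@@]1(O[Si](CC)(CC)CC)CC(=O)O[C@@]1(C)[C@@H]32 | intermediate
24 | Mannich base (C29 CH2NMe2 on the outer face) | CC(OCc4ccccc4)[C@]12C(=O)[C@@](C)(O[Si](CC)(CC)CC)[C@@H]3C=C(O[Si](CC)(CC)CC)[C@@]1(C)[C@@]1(O[Si](CC)(CC)CC)[C@H](CN(C)C)C(=O)O[C@@]1(C)[C@@H]32 | intermediate
25 | trimethylammonium iodide of the Mannich base | CC(OCc4ccccc4)[C@]12C(=O)[C@@](C)(O[Si](CC)(CC)CC)[C@@H]3C=C(O[Si](CC)(CC)CC)[C@@]1(C)[C@@]1(O[Si](CC)(CC)CC)[C@H](C[N+](C)(C)C)C(=O)O[C@@]1(C)[C@@H]32.[I-] | intermediate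
26 | α-methylene lactone (C29=C30H2) | CC(OCc4ccccc4)[C@]12C(=O)[C@@](C)(O[Si](CC)(CC)CC)[C@@H]3C=C(O[Si](CC)(CC)CC)[C@@]1(C)[C@@]1(O[Si](CC)(CC)CC)C(=C)C(=O)O[C@@]1(C)[C@@H]32 | intermediate
27 | C29-methyl lactone with free C6 carbinol (C30 cis to C25) | CC(O)[C@]12C(=O)[C@@](C)(O[Si](CC)(CC)CC)[C@@H]3C=C(O[Si](CC)(CC)CC)[C@@]1(C)[C@@]1(O[Si](CC)(CC)CC)[C@@H](C)C(=O)O[C@@]1(C)[C@@H]32 | intermediate
28 | C6 methyl ketone (acetyl on C8) | CC(=O)[C@]12C(=O)[C@@](C)(O[Si](CC)(CC)CC)[C@@H]3C=C(O[Si](CC)(CC)CC)[C@@]1(C)[C@@]1(O[Si](CC)(CC)CC)[C@@H](C)C(=O)O[C@@]1(C)[C@@H]32 | intermediate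
29 | (E)-but-2-enal | C/C=C/C=O | starting material
30 | lithium aldolate (C4 O–Li) | C/C=C/C(O[Li])CC(=O)[C@]12C(=O)[C@@](C)(O[Si](CC)(CC)CC)[C@@H]3C=C(O[Si](CC)(CC)CC)[C@@]1(C)[C@@]1(O[Si](CC)(CC)CC)[C@@H](C)C(=O)O[C@@]1(C)[C@@H]32 | intermediate
31 | C4 mesylate of the aldol adduct | C/C=C/C(OS(C)(=O)=O)CC(=O)[C@]12C(=O)[C@@](C)(O[Si](CC)(CC)CC)[C@@H]3C=C(O[Si](CC)(CC)CC)[C@@]1(C)[C@@]1(O[Si](CC)(CC)CC)[C@@H](C)C(=O)O[C@@]1(C)[C@@H]32 | intermediate
32 | C6 (2E,4E)-hexa-2,4-dienoyl ketone with C23 triethylsilyl enol ether | C/C=C/C=C/C(=O)[C@]12C(=O)[C@@](C)(O[Si](CC)(CC)CC)[C@@H]3C=C(O[Si](CC)(CC)CC)[C@@]1(C)[C@@]1(O[Si](CC)(CC)CC)[C@@H](C)C(=O)O[C@@]1(C)[C@@H]32 | intermediate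
33 | (2E,4E)-hexa-2,4-dienoic acid | C/C=C/C=C/C(O)=O | starting material
34 | (2E,4E)-hexa-2,4-dienoyl chloride | C/C=C/C=C/C(Cl)=O | intermediate
35 | bis(triethylsilyl) ether of the target (O13 and O28) | C/C=C/C=C/C(=O)[C@]12C(=O)[C@@](C)(O[Si](CC)(CC)CC)[C@@H]3\C(=C(O)/C=C/C=C/C)C(=O)[C@@]1(C)[C@@]1(O[Si](CC)(CC)CC)[C@@H](C)C(=O)O[C@@]1(C)[C@@H]32 | intermediate
36 | CNP0231466.1 | C/C=C/C=C/C(=O)[C@]12C(=O)[C@@](C)(O)[C@@H]3\C(=C(O)/C=C/C=C/C)C(=O)[C@@]1(C)[C@@]1(O)[C@@H](C)C(=O)O[C@@]1(C)[C@@H]32 | target

Total step count: 21. Longest linear sequence: 20 steps (steps 1 to 18, 20 and 21; step 19 is a side branch).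

Steps most likely to fail

Step 14. The oxidative coupling may not take place at the fully substituted enol ether carbon, the metallacycle may form on the exo face (wrong C27/C34 pair), or the titanium may simply reduce the ketone. The fallback uses known chemistry, sets out from 20 and comes back at 23. Irradiation of 20 (about 300 nm, benzene) should give, by intramolecular Paternò–Büchi reaction (C34–C27 first by the rule of five, then O33–C29), the ring C-fused oxetane F1. Carbonylative ring expansion of F1 with Co2(CO)8 as catalyst under CO pressure in 1,2-dimethoxyethane inserts CO into the less hindered O33–C29 bond and returns lactone 23.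

Step 6. The amide base may remove the γ-hydrogen on C36 instead of an isoxazole methyl hydrogen, or the lithiated methyl group may add to the C9 carbonyl. The fallback sets out from 9 and comes back at 11, and closes ring B through a ketone enolate instead. The isoxazole of 9 is opened first (Mo(CO)6 in wet MeCN, then aqueous oxalic acid) to the 3-substituted pentane-2,4-dione F2, whose two acetyl groups are equivalent. O-Silylation (t-BuMe2SiCl, imidazole) gives the mono silyl enol ether F3. Its remaining acetyl group is deprotonated fast and kinetically at the methyl group (LiN(i-Pr)2, −78 °C), the enolate closes ring B by Michael addition to C14, and MeI traps the new C9 enolate to give the bicyclic β-silyloxy enone F4. Condensation with NH2OH·HCl in pyridine/EtOH (nitrogen displaces the silyloxy group at C27, oxygen closes on C23) rebuilds the isoxazole and gives 11.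

Step 15. The lactone enolate may expel the C27 silyloxy group (β-elimination) or attack the C9 ketone. The fallback sets out from 23 and comes back at 27 without forming an enolate. Heating 23 with tert-butoxybis(dimethylamino)methane in toluene should give the α-(dimethylaminomethylene) lactone F5. Hydrogenation of F5 over Pd(OH)2/C reduces the enamine double bond, dimethylamine is lost, the resulting methylene group is reduced from the outer face and the benzyl ether is cleaved, which gives 27 directly.

Further compounds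
F1 | step 14 | oxetane fused to ring C (O33–C34–C27–C29), other groups as in 23 | CC(OCc4ccccc4)[C@]12C(=O)[C@@](C)(O[Si](CC)(CC)CC)[C@@H]3C=C(O[Si](CC)(CC)CC)[C@@]1(C)[C@@]1(O[Si](CC)(CC)CC)CO[C@@]1(C)[C@@H]32
F2 | step 6 | 3-substituted pentane-2,4-dione on C8 of enone 9 (isoxazole opened) | CC(=C)[C@@H]1[C@](C(OCc3ccccc3)C)(C(C(C)=O)C(C)=O)C(=O)C=C1
F3 | step 6 | mono tert-butyldimethylsilyl enol ether of F2 | CC(=C)[C@@H]1[C@](C(OCc3ccccc3)C)(C(C(C)=O)=C(C)O[Si](C)(C)C(C)(C)C)C(=O)C=C1
F4 | step 6 | bicyclic β-silyloxy enone: ring B closed, C23 ketone, C25=C27(OSi-t-BuMe2)CH3, C11 H(CH3) | CC(=C)[C@H]1[C@H]2CC(=O)C(=C(C)O[Si](C)(C)C(C)(C)C)[C@]1(C(OCc4ccccc4)C)C(=O)[C@H]2C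
F5 | step 15 | α-(dimethylaminomethylene) lactone derived from 23 | CC(OCc4ccccc4)[C@]12C(=O)[C@@](C)(O[Si](CC)(CC)CC)[C@@H]3C=C(O[Si](CC)(CC)CC)[C@@]1(C)[C@@]1(O[Si](CC)(CC)CC)C(=CN(C)C)C(=O)O[C@@]1(C)[C@@H]32
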